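A direct plan would oxidise 2,4,6-tribromophenol A1 to 2,6-dibromo-1,4-benzoquinone A2, add 2,4-dibromophenol A3 to the C–H carbon of A2, reduce to 3,5-dibromo-2-(2,4-dibromophenoxy)benzene-1,4-diol A4 and methylate one of the two OH groups of A4.
Its weakest step would be the addition of the phenoxide of A3 to quinone A2: a hindered, electron-poor phenoxide would have to choose the C–H carbon of A2 over addition–elimination at C–Br, a second addition and redox scrambling, while excess A2 is spent as oxidant.
Next would be the mono-O-methylation of A4 on the most advanced material: the two OH groups differ little in acidity, the wanted one lies between two bromines, and isomeric or doubly methylated ethers would be hard to remove.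
Third would be the nitric acid oxidation of A1 to A2: a hazardous step that discards a bromine to reach a six-carbon quinone, with little gain in complexity.

**Plan of the new route**
The retrosynthesis cuts the C1–OH bond of ring A back to a C1–CHO group (Baeyer–Villiger), then the bond between the ether oxygen and C1' of ring B (not the ring A C2–O bond), then the two C–Br bonds of ring A.
This leads to 2-hydroxy-4-methoxybenzaldehyde, whose carbons map one to one onto ring A, and to ring B as an aryl cation equivalent, a diaryl-λ3-iodane made from 2,4-dibromo-1-iodobenzene.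
The enabling feature: ring B (C1'–C6') carries no oxygen but the ether oxygen, so it can be the electrophile. In ring A the ether oxygen (C2) is ortho to the free-OH carbon (C1), and Br at C3/C5 lie ortho/para to the C2 oxygen and ortho to the C4 methoxy group, which is a salicylaldehyde pattern.
Neither ring is built: ring A is completed first (OMe, both Br, the nucleophilic oxygen), ring B is then joined to that oxygen, and the free OH arises last from carbon.
No quinone or hydroquinone occurs, so the ether-forming step has no site choice and no two OH groups must be told apart. The three oxygens of ring A have three origins (purchased OMe, salicylaldehyde OH, formyl carbon), and no nitric acid oxidation is needed.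

Key step: step 3

Remark: the target has no stereocentre and no hindered axis, so no step has to set configuration; compounds 1, 3 and 4 are taken as commercial.

Step 1
Reactants: 1 2-hydroxy-4-methoxybenzaldehyde
Product: 2 3,5-dibromo-2-hydroxy-4-methoxybenzaldehyde
Conditions: Br2 (2.1 equiv), NaOAc (2.2 equiv), AcOH, rt
Reagents that add atoms: bromine, BrBr
Why: Electrophilic aromatic bromination: C5 (para to OH, ortho to OMe) and C3 (ortho to both) are the only positions activated by the two oxygen donors and are meta to the formyl group, whereas C6 is meta to both donors, so the 3,5-dibromide should form cleanly.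

Step 2
Reactants: 3 2,4-dibromo-1-iodobenzene; 4 1,3,5-trimethoxybenzene
Product: 6 (2,4-dibromophenyl)(2,4,6-trimethoxyphenyl)iodonium tosylate, via hydroxy(tosyloxy)iodoarene 5 (not isolated)
Conditions: mCPBA (1.05 equiv), TsOH·H2O (1.05 equiv), MeCN, 77 °C, 30 min; then 4 (1.05 equiv), 77 °C, 10 min; precipitation with Et2O
Reagents that add atoms: p-toluenesulfonic acid, Cc1ccc(cc1)S(=O)(=O)O
Why: The peracid oxidises the aryl iodide in the presence of TsOH to the hydroxy(tosyloxy)-λ3-iodane 5, whose electrophilic iodine is attacked by the very electron-rich 1,3,5-trimethoxybenzene with loss of water (electrophilic aromatic substitution), the one-pot synthesis of aryl(2,4,6-trimethoxyphenyl)iodonium tosylates, which tolerates halogens and ortho substituents.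

Step 3
Reactants: 2 3,5-dibromo-2-hydroxy-4-methoxybenzaldehyde (1.0 equiv); 6 (2,4-dibromophenyl)(2,4,6-trimethoxyphenyl)iodonium tosylate (1.2 equiv)
Product: 7 3,5-dibromo-2-(2,4-dibromophenoxy)-4-methoxybenzaldehyde
Conditions: K2CO3 (1.5 equiv), MeCN, 60 °C
Reagents that add atoms: none
Why: The phenoxide of 2 should replace tosylate on the iodine of 6 to give a T-shaped aryl(aryloxy)-λ3-iodane, and ligand coupling through a three-centre transition state at C1' of ring B should form the O–C1' bond and release 2-iodo-1,3,5-trimethoxybenzene. The closest known reaction type is the transition-metal-free O-arylation of phenols with diaryliodonium salts, which is established for 2,6-disubstituted and polybrominated phenoxides and for aryl(2,4,6-trimethoxyphenyl)iodonium salts. No ring is closed and no stereocentre is formed. The step needs transfer of the right aryl group, which is secured because the electron-poor, ortho-brominated ring B couples while the electron-rich trimethoxyphenyl group stays on iodine. It needs O- rather than C-arylation, which is secured because C1, C3 and C5 of the phenoxide all carry substituents. It must leave four aryl bromides and the aldehyde untouched, which the absence of a transition metal and of any strong base should secure, and this polarity reversal of ring B lets two phenol-type fragments be joined without a quinone.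

Step 4
Reactants: 7 3,5-dibromo-2-(2,4-dibromophenoxy)-4-methoxybenzaldehyde
Product: 9 3,5-dibromo-2-(2,4-dibromophenoxy)-4-methoxyphenol, via aryl formate 8 (not isolated)
Conditions: mCPBA (2.0 equiv), CH2Cl2, rt → 40 °C; then MeOH, K2CO3 (0.2 equiv), 0 °C → rt; aq. NH4Cl
Reagents that add atoms: 3-chloroperoxybenzoic acid, O=C(OO)c1cccc(Cl)c1
Why: Baeyer–Villiger (Dakin-type) oxidation: the peracid adds to the formyl group and the aryl group, supported by the ortho aryloxy and para methoxy oxygens, migrates to oxygen to give formate 8, which is methanolysed to the phenol, a reaction type that should carry over from other polybrominated 2-aryloxybenzaldehydes; the C1 oxygen is created only after the ether is in place, so it needs no protection and no differentiation.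

**Compound list**
1 | 2-hydroxy-4-methoxybenzaldehyde | COc1ccc(C=O)c(O)c1 | starting material
2 | 3,5-dibromo-2-hydroxy-4-methoxybenzaldehyde | COc1c(Br)cc(C=O)c(O)c1Br | intermediate
3 | 2,4-dibromo-1-iodobenzene | Brc1ccc(I)c(Br)c1 | starting material
4 | 1,3,5-trimethoxybenzene | COc1cc(OC)cc(OC)c1 | starting material
5 | 2,4-dibromo-1-[hydroxy(tosyloxy)iodo]benzene | Cc1ccc(cc1)S(=O)(=O)OI(O)c1ccc(Br)cc1Br | intermediate (not isolated)
6 | (2,4-dibromophenyl)(2,4,6-trimethoxyphenyl)iodonium 4-methylbenzenesulfonate | COc1cc(OC)c([I+]c2ccc(Br)cc2Br)c(OC)c1.Cc1ccc(cc1)S(=O)(=O)[O-] | intermediate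
7 | 3,5-dibromo-2-(2,4-dibromophenoxy)-4-methoxybenzaldehyde | COc1c(Br)cc(C=O)c(Oc2ccc(Br)cc2Br)c1Br | intermediate
8 | 3,5-dibromo-2-(2,4-dibromophenoxy)-4-methoxyphenyl formate | COc1c(Br)cc(OC=O)c(Oc2ccc(Br)cc2Br)c1Br | intermediate (not isolated)
9 | 3,5-dibromo-2-(2,4-dibromophenoxy)-4-methoxyphenol (achiral) | COc1c(Br)cc(O)c(Oc2ccc(Br)cc2Br)c1Br | target

**Step count and risks**
Total step count: 4. Longest linear sequence: 3 steps (1 → 2 → 7 → 9); step 2 is a one-step branch that supplies 6.

Steps most likely to fail:

Step 3. Ligand coupling at the hindered, weakly nucleophilic phenoxide of 2 may be too slow, so that base-induced decomposition of 6 takes over. The fallback changes the order of events. The unhindered phenol 1 would be arylated with 6 (K2CO3, MeCN, 40 °C) to 2-(2,4-dibromophenoxy)-4-methoxybenzaldehyde F1. F1 would then be dibrominated (Br2, NaOAc, AcOH, 50 °C) at C5 and C3 of ring A, the positions to which the methoxy group (ortho), the aryloxy group (para and ortho) and the formyl group (meta) all direct, while ring B is deactivated by its two bromines. This sets out from 1 and 6 and returns to the route at 7.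

Step 4. Hydride instead of aryl migration in the peracid adduct may give the benzoic acid, or the crowded carbonyl may resist addition. The fallback turns the formyl group into an acetyl group, which has no hydrogen to migrate. From 7, MeMgBr (THF, −78 °C; aryl bromides do not exchange with this reagent) would give racemic 1-[3,5-dibromo-2-(2,4-dibromophenoxy)-4-methoxyphenyl]ethanol F2. MnO2 (CH2Cl2, rt) would give 1-[3,5-dibromo-2-(2,4-dibromophenoxy)-4-methoxyphenyl]ethanone F3. Baeyer–Villiger oxidation with CF3CO3H (from (CF3CO)2O and urea·H2O2, Na2HPO4, CH2Cl2; aryl migrates in preference to methyl) would give 3,5-dibromo-2-(2,4-dibromophenoxy)-4-methoxyphenyl acetate F4. Methanolysis (K2CO3, MeOH) would return to the route at 9.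

Step 2. Oxidation of the electron-poor, ortho-substituted iodoarene 3 may stall, or the peracid may consume the trimethoxybenzene. The fallback gives up trivalent iodine. Iodine–magnesium exchange on 3 (i-PrMgCl·LiCl, THF, −40 °C, selective for C–I), then B(OMe)3 and aqueous acid, would give (2,4-dibromophenyl)boronic acid F5. A Chan–Lam oxidative coupling of F5 with 2 (Cu(OAc)2, divalent copper, 1 equiv, pyridine, 4 Å molecular sieves, CH2Cl2, air, rt) would form the same O–C1' bond without oxidative addition into any C–Br bond. This sets out from 3 and returns to the route at 7.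

**Further compounds**
F1 | step 3 | 2-(2,4-dibromophenoxy)-4-methoxybenzaldehyde | COc1ccc(C=O)c(Oc2ccc(Br)cc2Br)c1
F2 | step 4 | 1-[3,5-dibromo-2-(2,4-dibromophenoxy)-4-methoxyphenyl]ethanol (racemic) | COc1c(Br)cc(C(C)O)c(Oc2ccc(Br)cc2Br)c1Br
F3 | step 4 | 1-[3,5-dibromo-2-(2,4-dibromophenoxy)-4-methoxyphenyl]ethanone | COc1c(Br)cc(C(C)=O)c(Oc2ccc(Br)cc2Br)c1Br
F4 | step 4 | 3,5-dibromo-2-(2,4-dibromophenoxy)-4-methoxyphenyl acetate | COc1c(Br)cc(OC(C)=O)c(Oc2ccc(Br)cc2Br)c1Br
F5 | step 2 | (2,4-dibromophenyl)boronic acid | OB(O)c1ccc(Br)cc1Br
A1 | direct plan | 2,4,6-tribromophenol | Oc1c(Br)cc(Br)cc1Br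
A2 | direct plan | 2,6-dibromo-1,4-benzoquinone | O=C1C=C(Br)C(=O)C(Br)=C1
A3 | direct plan | 2,4-dibromophenol | Oc1ccc(Br)cc1Br
A4 | direct plan | 3,5-dibromo-2-(2,4-dibromophenoxy)benzene-1,4-diol | Oc1cc(Br)c(O)c(Br)c1Oc1ccc(Br)cc1Br
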